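**Strategy.** The 28-membered lactone ring is opened at the central C20=C21 bond of the C16–C25 pentaene and at the C1–O–C27 ester. Because C20=C21 sits between two E,E-dienes (C16–C19 and C22–C25), it can be carried as a C20≡C21 alkyne. Ring-closing alkyne metathesis of two methyl-capped dienynes then forms that bond and the macrocycle in one operation without touching the four preformed olefins, and trans-hydrosilylation/protodesilylation sets the last E-alkene. The cyclisation substrate is the hexa-TBS ester of a C1–C20 acid with a C21–C27 alcohol, each arm ending in a methyl-capped (E,E)-dienyne installed by Horner–Wadsworth–Emmons olefination with one common enynyl phosphonate.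

Key step: step 32

**Remarks**
- Numbering and abbreviations: chain fragments carry the macrolide numbers (C1 = lactone carbonyl, C2 bears ethyl, C14 and C26 bear methyl, C27 = ester carbinol). TBS = tert-butyldimethylsilyl, PMB = 4-methoxybenzyl, Bn = benzyl, Xc = (4S)-4-benzyl-2-oxo-1,3-oxazolidin-3-yl, Ipc = isopinocampheyl.
- Assumption: glutaraldehyde 23 is used as the anhydrous monomer, freshly obtained from the commercial aqueous solution by extraction, drying and distillation.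
- Assumption: the allylborane of step 16 is the preformed, magnesium-salt-free B-allyldiisopinocampheylborane of the (−)-α-pinene series (from (+)-Ipc2BOMe and allylMgBr), written l-Ipc2B(allyl).
- Assumption: step 33 is expected to give C20- and C21-silyl regioisomers that converge in step 34; 44 is drawn as the C21 isomer.
- Intermediate 32 is an epimeric mixture at C3.

**Part A – enynyl phosphonate 6**

Step 1
Reactants: 1 but-2-yn-1-ol
Product: 3 ethyl (2E)-hex-2-en-4-ynoate, via but-2-ynal 2 (not isolated)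
Conditions: MnO2 (activated, 10 equiv), Ph3P=CHCO2Et, CH2Cl2, rt
Reagents that add atoms: ethyl (triphenylphosphoranylidene)acetate, SMILES CCOC(=O)C=P(c1ccccc1)(c1ccccc1)c1ccccc1
Why: MnO2 oxidises the propargylic alcohol to the volatile ynal, which is trapped as it forms by the stabilised ylide (tandem oxidation–Wittig olefination), and a stabilised ylide should give the E-enoate.

Step 2
Reactants: 3 ethyl (2E)-hex-2-en-4-ynoate
Product: 4 (2E)-hex-2-en-4-yn-1-ol
Conditions: i-Bu2AlH (2.2 equiv), CH2Cl2, −78 °C; aq. potassium sodium tartrate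
Reagents that add atoms: none
Why: 1,2-reduction of a conjugated ester to the allylic alcohol by i-Bu2AlH at low temperature leaves the olefin and the alkyne untouched.

Step 3
Reactants: 4 (2E)-hex-2-en-4-yn-1-ol
Product: 5 (2E)-1-bromohex-2-en-4-yne
Conditions: PBr3 (0.4 equiv), Et2O, 0 °C
Reagents that add atoms: phosphorus tribromide, SMILES BrP(Br)Br
Why: Bromination of a primary allylic alcohol through its phosphite ester (SN2) should give the conjugated E bromide, which is also the thermodynamically preferred allylic isomer.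

Step 4
Reactants: 5 (2E)-1-bromohex-2-en-4-yne
Product: 6 diethyl [(2E)-hex-2-en-4-yn-1-yl]phosphonate
Conditions: P(OEt)3 (neat), 120 °C
Reagents that add atoms: triethyl phosphite, SMILES CCOP(OCC)OCC
Why: Michaelis–Arbuzov reaction of a reactive primary allylic bromide, driven by loss of bromoethane.

**Part B – butanoyl imide 9**

Step 5
Reactants: 7 (4S)-4-benzyl-1,3-oxazolidin-2-one; 8 butanoyl chloride
Product: 9 (4S)-4-benzyl-3-butanoyl-1,3-oxazolidin-2-one
Conditions: n-BuLi, THF, −78 °C; then 8, −78 → 0 °C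
Reagents that add atoms: none
Why: N-acylation of the lithiated oxazolidinone by an acid chloride is the standard preparation of aldol imides.

**Part C – alcohol 17 (C21–C27)**

Step 6
Reactants: 10 (4S)-4-benzyl-3-propanoyl-1,3-oxazolidin-2-one; 11 acetaldehyde
Product: 12 (4S)-4-benzyl-3-[(2S,3R)-3-hydroxy-2-methylbutanoyl]-1,3-oxazolidin-2-one
Conditions: Bu2BOTf, Et3N, CH2Cl2, −78 → 0 °C; then 11, −78 → 0 °C; pH 7 buffer, MeOH, H2O2
Reagents that add atoms: none
Why: Evans syn-aldol reaction, in which the Z-dibutylboron enolate reacts through a Zimmerman–Traxler chair with the enolate face opposite the auxiliary benzyl group exposed, setting C26 and C27 in the syn (2S,3R) sense.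

Step 7
Reactants: 12 aldol adduct
Product: 13 (4S)-4-benzyl-3-[(2S,3R)-3-(tert-butyldimethylsilyloxy)-2-methylbutanoyl]-1,3-oxazolidin-2-one
Conditions: TBSOTf, 2,6-lutidine, CH2Cl2, 0 °C
Reagents that add atoms: tert-butyldimethylsilyl triflate, SMILES CC(C)(C)[Si](C)(C)OS(=O)(=O)C(F)(F)F
Why: Silylation of a secondary alcohol with a silyl triflate and a hindered base blocks retro-aldol cleavage in the next step.

Step 8
Reactants: 13 silyl ether
Product: 14 (2R,3R)-3-(tert-butyldimethylsilyloxy)-2-methylbutan-1-ol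
Conditions: LiBH4, MeOH (1 equiv), THF, 0 °C
Reagents that add atoms: none
Why: Reductive cleavage of the N-acyl oxazolidinone by LiBH4 gives the primary alcohol without epimerisation and returns the auxiliary.

Step 9
Reactants: 14 primary alcohol
Product: 15 (2S,3R)-3-(tert-butyldimethylsilyloxy)-2-methylbutanal
Conditions: Dess–Martin periodinane, CH2Cl2, 0 °C → rt
Reagents that add atoms: none
Why: Dess–Martin oxidation is a near-neutral oxidation that should not epimerise the α-methyl aldehyde, which is used at once.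

Step 10
Reactants: 15 aldehyde; 6 enynyl phosphonate
Product: 16 tert-butyldimethyl{[(2R,3R,4E,6E)-3-methyldeca-4,6-dien-8-yn-2-yl]oxy}silane
Conditions: 6, LiN(SiMe3)2, THF, −78 °C; then 15, −78 → 0 °C
Reagents that add atoms: none
Why: Horner–Wadsworth–Emmons olefination with the lithiated allylic phosphonate attacks the aldehyde at the carbon next to phosphorus and eliminates phosphate to the E olefin (C24=C25), the cold, non-equilibrating conditions preserving C26.

Step 11
Reactants: 16 silyl ether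
Product: 17 (2R,3R,4E,6E)-3-methyldeca-4,6-dien-8-yn-2-ol
Conditions: Bu4NF, THF, rt
Reagents that add atoms: none
Why: Fluoride cleavage of a secondary TBS ether; the dienyne is inert to fluoride.

**Part D – aldehyde 22 (C13–C16)**

Step 12
Reactants: 10 (4S)-4-benzyl-3-propanoyl-1,3-oxazolidin-2-one; 18 (benzyloxy)acetaldehyde
Product: 19 (4S)-4-benzyl-3-[(2S,3S)-4-(benzyloxy)-3-hydroxy-2-methylbutanoyl]-1,3-oxazolidin-2-one
Conditions: Bu2BOTf, Et3N, CH2Cl2, −78 → 0 °C; then 18, −78 → 0 °C; pH 7 buffer, MeOH, H2O2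
Reagents that add atoms: none
Why: Evans syn-aldol reaction with the same auxiliary-controlled chair transition state as in step 6 sets C14 (methyl) and C15 (oxygen) syn with the target configuration.

Step 13
Reactants: 19 aldol adduct
Product: 20 (4S)-4-benzyl-3-[(2S,3S)-4-(benzyloxy)-3-(tert-butyldimethylsilyloxy)-2-methylbutanoyl]-1,3-oxazolidin-2-one
Conditions: TBSOTf, 2,6-lutidine, CH2Cl2, 0 °C
Reagents that add atoms: tert-butyldimethylsilyl triflate, SMILES CC(C)(C)[Si](C)(C)OS(=O)(=O)C(F)(F)F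
Why: Silylation installs the C15 silyl ether that is carried to the end.

Step 14
Reactants: 20 silyl ether
Product: 21 (2R,3S)-4-(benzyloxy)-3-(tert-butyldimethylsilyloxy)-2-methylbutan-1-ol
Conditions: LiBH4, MeOH (1 equiv), THF, 0 °C
Reagents that add atoms: none
Why: Reductive removal of the auxiliary by LiBH4, as in step 8.

Step 15
Reactants: 21 primary alcohol
Product: 22 (2S,3S)-4-(benzyloxy)-3-(tert-butyldimethylsilyloxy)-2-methylbutanal
Conditions: Dess–Martin periodinane, CH2Cl2, 0 °C → rt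
Reagents that add atoms: none
Why: Dess–Martin oxidation to the C13 aldehyde without loss of the C14 configuration.

**Part E – main chain**

Step 16
Reactants: 23 pentanedial (glutaraldehyde)
Product: 24 (4S,8S)-undeca-1,10-diene-4,8-diol
Conditions: l-Ipc2B(allyl) (2.3 equiv), Et2O, −78 °C; then NaOH, H2O2, rt
Reagents that add atoms: B-allyldiisopinocampheylborane of the (−)-α-pinene series, SMILES C=CCB([C@H]1C[C@H]2C[C@@H]([C@@H]1C)C2(C)C)[C@H]1C[C@H]2C[C@@H]([C@@H]1C)C2(C)C
Why: Brown allylboration, in which each aldehyde reacts through a chair six-membered transition state and this reagent antipode (the one that turns butanal into (S)-hept-1-en-4-ol) sets C5 and C9 as S, the two-fold addition leaving stereochemical error mainly as the separable meso diol.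

Step 17
Reactants: 24 diene diol
Product: 25 (4S,8S)-4,8-bis[(4-methoxybenzyl)oxy]undeca-1,10-diene
Conditions: NaH, PMBCl, Bu4NI (cat.), THF/DMF, 0 °C → rt
Reagents that add atoms: 4-methoxybenzyl chloride, SMILES COc1ccc(CCl)cc1
Why: Williamson etherification installs the β-alkoxy group needed to direct the aldol in step 19.

Step 18
Reactants: 25 bis-PMB ether
Product: 26 (4S,8S)-4,8-bis[(4-methoxybenzyl)oxy]undec-10-en-2-one
Conditions: PdCl2 (10 mol %), CuCl, O2 (1 atm), DMF/H2O, rt, stopped near half conversion; recovered 25 recycled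
Reagents that add atoms: water, SMILES O
Why: Tsuji–Wacker oxidation gives the methyl ketone by Markovnikov hydroxypalladation with water as the oxygen source and O2 as terminal oxidant, and because 25 is C2-symmetric either olefin gives the same mono-ketone, so the only cost is the statistical conversion limit.

Step 19
Reactants: 26 methyl ketone; 22 aldehyde
Product: 27 C3–C16 aldol adduct (13-hydroxy-11-ketone; 5,9-bis-PMB ether, 15-TBS ether, 16-Bn ether, terminal vinyl at C3)
Conditions: 26, Bu2BOTf, i-Pr2NEt, Et2O, −78 °C; then 22, −78 °C; pH 7 buffer, MeOH, H2O2, 0 °C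
Reagents that add atoms: none
Why: Boron-mediated 1,5-anti aldol reaction of a β-alkoxy methyl ketone, in which the β-PMB ether at C9 dictates the face of the kinetic dibutylboron enolate and sets C13 anti to C9 (and anti to the C14 methyl), while the syn α-methyl-β-silyloxy aldehyde has only a weak facial bias toward unsubstituted boron enolates.

Step 20
Reactants: 27 β-hydroxy ketone
Product: 28 C3–C16 11,13-anti diol
Conditions: Me4NBH(OAc)3, MeCN/AcOH, −30 °C
Reagents that add atoms: none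
Why: Evans–Saksena reduction, in which the C13 hydroxyl binds boron and delivers hydride intramolecularly through a chair transition state, setting C11 1,3-anti to C13 and therefore syn to C9.

Step 21
Reactants: 28 diol
Product: 29 C3–C16 11,13,15-tris-TBS ether (5,9-bis-PMB, 16-Bn)
Conditions: TBSOTf, 2,6-lutidine, CH2Cl2, −78 → 0 °C
Reagents that add atoms: tert-butyldimethylsilyl triflate, SMILES CC(C)(C)[Si](C)(C)OS(=O)(=O)C(F)(F)F
Why: The silyl triflate silylates both secondary hydroxyls, including the hindered C13 position.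

Step 22
Reactants: 29 bis-PMB ether
Product: 30 C3–C16 5,9-diol (11,13,15-tris-TBS, 16-Bn)
Conditions: DDQ, CH2Cl2/pH 7 buffer, 0 °C
Reagents that add atoms: none
Why: Oxidative cleavage of the electron-rich PMB ethers by DDQ leaves the benzyl ether, the silyl ethers and the terminal olefin untouched; it is done before any conjugated diene is present.

Step 23
Reactants: 30 diol
Product: 31 C3–C16 5,9,11,13,15-penta-TBS ether (16-Bn, terminal vinyl at C3)
Conditions: TBSOTf, 2,6-lutidine, CH2Cl2, −78 → 0 °C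
Reagents that add atoms: tert-butyldimethylsilyl triflate, SMILES CC(C)(C)[Si](C)(C)OS(=O)(=O)C(F)(F)F
Why: Silylation brings C5 and C9 to the protecting group that is kept to the end.

Step 24
Reactants: 31 terminal olefin
Product: 33 C3 aldehyde (penta-TBS 16-Bn ether), via vicinal diol 32 (not isolated)
Conditions: OsO4 (2 mol %), NaIO4, 2,6-lutidine, dioxane/H2O, rt
Reagents that add atoms: osmium tetroxide, SMILES O=[Os](=O)(=O)=O; sodium periodate, SMILES [Na+].[O-]I(=O)(=O)=O
Why: Lemieux–Johnson oxidation dihydroxylates the only olefin with catalytic OsO4 (regenerated by periodate) and cleaves the diol to the C3 aldehyde, and it is gentler on the benzyl ether than ozone.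

Step 25
Reactants: 33 C3 aldehyde; 9 butanoyl imide
Product: 34 C1–C16 aldol adduct (C1 imide, 2-ethyl, 3-hydroxy; penta-TBS, 16-Bn)
Conditions: 9, Bu2BOTf, Et3N, CH2Cl2, −78 → 0 °C; then 33, −78 → 0 °C; pH 7 buffer, MeOH, H2O2
Reagents that add atoms: none
Why: Evans syn-aldol reaction, in which the auxiliary-controlled Z-boron enolate overrides the remote C5 centre and sets C2 (ethyl) and C3 (hydroxyl) syn with the target configuration.

Step 26
Reactants: 34 aldol adduct
Product: 35 C1–C16 hexa-TBS imide (16-Bn)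
Conditions: TBSOTf, 2,6-lutidine, CH2Cl2, 0 °C
Reagents that add atoms: tert-butyldimethylsilyl triflate, SMILES CC(C)(C)[Si](C)(C)OS(=O)(=O)C(F)(F)F
Why: Silylation of the C3 hydroxyl completes the set of six silyl ethers and prevents retro-aldol cleavage.

Step 27
Reactants: 35 benzyl ether
Product: 36 C1–C16 hexa-TBS imide with free C16 hydroxyl
Conditions: H2 (1 atm), Pd(OH)2/C, EtOAc, rt
Reagents that add atoms: none
Why: Hydrogenolysis of the benzyl ether is clean here because no olefin is present; the C-benzyl group of the auxiliary and the silyl ethers are inert.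

Step 28
Reactants: 36 primary alcohol
Product: 37 C1–C16 hexa-TBS imide C16 aldehyde
Conditions: Dess–Martin periodinane, CH2Cl2, 0 °C → rt
Reagents that add atoms: none
Why: Dess–Martin oxidation gives the α-silyloxy aldehyde without epimerising C15; it is used directly.

Step 29
Reactants: 37 C16 aldehyde; 6 enynyl phosphonate
Product: 38 C1–C20 dienyne imide (hexa-TBS, methyl-capped C20 alkyne)
Conditions: 6, LiN(SiMe3)2, THF, −78 °C; then 37, −78 → 0 °C
Reagents that add atoms: none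
Why: Horner–Wadsworth–Emmons olefination forms the E C16=C17 bond; the stabilised phosphonate anion should add to the aldehyde much faster than to the hindered imide and is too weak a base at −78 °C to epimerise C15.

Step 30
Reactants: 38 dienyne imide
Product: 40 C1–C20 dienyne acid (hexa-TBS), via peroxy acid 39 (not isolated)
Conditions: LiOH, H2O2, THF/H2O, 0 °C → rt; Na2SO3; aq. HCl to pH 4
Reagents that add atoms: hydrogen peroxide, SMILES OO
Why: Hydroperoxide attacks the exocyclic imide carbonyl selectively even in hindered cases, sulfite reduces the peracid, and the nucleophilic peroxide does not epoxidise the unactivated dienyne.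

Step 31
Reactants: 40 acid; 17 alcohol
Product: 42 ester-linked bis(dienyne) with six TBS ethers, via mixed anhydride 41 (not isolated)
Conditions: 40, 2,4,6-Cl3C6H2COCl, Et3N, toluene, rt; then 17, DMAP, toluene, rt → 40 °C
Reagents that add atoms: none
Why: Yamaguchi esterification acylates the secondary alcohol through the mixed anhydride and the acylpyridinium with retention at C27; the C3 silyl ether and mild temperature guard against β-elimination and C2 epimerisation.

Step 32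
Reactants: 42 ester-linked bis(dienyne)
Product: 43 macrocyclic 20,21-didehydro tetraene-yne with six TBS ethers
Conditions: Mo(≡CC6H4OMe-4)(OSiPh3)3 (20 mol %), MS 5 Å, toluene (2 mM), rt → 60 °C
Reagents that add atoms: none
Why: The alkylidyne adds to one propynyl terminus by [2+2] cycloaddition, the metallacyclobutadiene cycloreverts to a chain-bound alkylidyne, and a second [2+2]/cycloreversion with the other terminus joins C20 to C21, expels but-2-yne (taken up by the sieves) and regenerates the catalyst. The closest known reaction type is ring-closing alkyne metathesis of 1,3-enynes to macrocyclic enynes, of which this diene–yne–diene is a longer conjugated member. The 28-membered ring is closed head-to-head between the two alkyne carbons, giving an endocyclic triple bond whose linear C19–C20≡C21–C22 unit fits easily in a ring of this size. No stereocentre is formed. The step needs alkyne-over-olefin chemoselectivity, which the alkylidyne provides because it does not engage olefins, the ester or silyl ethers, so the four E-olefins keep their geometry. It also needs cyclisation over oligomerisation, which high dilution, removal of but-2-yne and unhindered methyl-capped termini held away from the silyl ethers by the rigid E,E-dienes should secure.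

Step 33
Reactants: 43 macrocyclic enyne
Product: 44 macrocyclic C21-triethoxysilyl pentaene (C20/C21 regioisomers, hexa-TBS)
Conditions: (EtO)3SiH, [Cp*Ru(MeCN)3]PF6 (15 mol %), CH2Cl2, 0 °C → rt
Reagents that add atoms: triethoxysilane, SMILES CCO[SiH](OCC)OCC
Why: Ruthenium-catalysed trans-hydrosilylation adds H and Si to opposite faces of the triple bond, so C19 and C22 end up trans whichever carbon receives silicon.

Step 34
Reactants: 44 alkenylsilane
Product: 45 hexa-TBS all-E pentaene macrolide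
Conditions: AgF, THF/MeOH/H2O, rt, dark
Reagents that add atoms: none
Why: Fluoride-assisted transfer of the alkenyl group from silicon to silver and protonation replace silicon by hydrogen with retention, giving the E C20=C21 olefin under conditions that leave the TBS ethers and the lactone intact.

Step 35
Reactants: 45 hexa-TBS pentaene
Product: 46 target macrolide CNP0382847.1
Conditions: HF·pyridine, pyridine, THF, 0 °C → rt
Reagents that add atoms: none
Why: Buffered HF·pyridine removes all six TBS ethers under non-basic conditions, which avoids C5-alkoxide translactonisation and retro-aldol cleavage and limits ionisation of the C15 pentaenyl carbinol.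

**Compound list**

1 | but-2-yn-1-ol | CC#CCO | starting material
2 | but-2-ynal | CC#CC=O | intermediate (not isolated)
3 | ethyl (2E)-hex-2-en-4-ynoate | CC#C/C=C/C(=O)OCC | intermediate
4 | (2E)-hex-2-en-4-yn-1-ol | CC#C/C=C/CO | intermediate
5 | (2E)-1-bromohex-2-en-4-yne | CC#C/C=C/CBr | intermediate
6 | diethyl [(2E)-hex-2-en-4-yn-1-yl]phosphonate | CC#C/C=C/CP(=O)(OCC)OCC | intermediate
7 | (4S)-4-benzyl-1,3-oxazolidin-2-one | O=C1OC[C@H](Cc2ccccc2)N1 | starting material
8 | butanoyl chloride | CCCC(=O)Cl | starting material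
9 | (4S)-4-benzyl-3-butanoyl-1,3-oxazolidin-2-one | CCCC(=O)N1[C@@H](Cc2ccccc2)COC1=O | intermediate
10 | (4S)-4-benzyl-3-propanoyl-1,3-oxazolidin-2-one | CCC(=O)N1[C@@H](Cc2ccccc2)COC1=O | starting material
11 | acetaldehyde | CC=O | starting material
12 | (4S)-4-benzyl-3-[(2S,3R)-3-hydroxy-2-methylbutanoyl]-1,3-oxazolidin-2-one | C[C@@H](O)[C@H](C)C(=O)N1[C@@H](Cc2ccccc2)COC1=O | intermediate
13 | (4S)-4-benzyl-3-[(2S,3R)-3-(tert-butyldimethylsilyloxy)-2-methylbutanoyl]-1,3-oxazolidin-2-one | C[C@@H](O[Si](C)(C)C(C)(C)C)[C@H](C)C(=O)N1[C@@H](Cc2ccccc2)COC1=O | intermediate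
14 | (2R,3R)-3-(tert-butyldimethylsilyloxy)-2-methylbutan-1-ol | C[C@@H](O[Si](C)(C)C(C)(C)C)[C@H](C)CO | intermediate
15 | (2S,3R)-3-(tert-butyldimethylsilyloxy)-2-methylbutanal | C[C@@H](O[Si](C)(C)C(C)(C)C)[C@H](C)C=O | intermediate
16 | tert-butyldimethyl{[(2R,3R,4E,6E)-3-methyldeca-4,6-dien-8-yn-2-yl]oxy}silane | C[C@@H](O[Si](C)(C)C(C)(C)C)[C@H](C)/C=C/C=C/C#CC | intermediate
17 | (2R,3R,4E,6E)-3-methyldeca-4,6-dien-8-yn-2-ol (C21–C27 alcohol) | C[C@@H](O)[C@H](C)/C=C/C=C/C#CC | intermediate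
18 | (benzyloxy)acetaldehyde | O=CCOCc1ccccc1 | starting material
19 | (4S)-4-benzyl-3-[(2S,3S)-4-(benzyloxy)-3-hydroxy-2-methylbutanoyl]-1,3-oxazolidin-2-one | c1ccccc1COC[C@@H](O)[C@H](C)C(=O)N1[C@@H](Cc2ccccc2)COC1=O | intermediate
20 | (4S)-4-benzyl-3-[(2S,3S)-4-(benzyloxy)-3-(tert-butyldimethylsilyloxy)-2-methylbutanoyl]-1,3-oxazolidin-2-one | c1ccccc1COC[C@@H](O[Si](C)(C)C(C)(C)C)[C@H](C)C(=O)N1[C@@H](Cc2ccccc2)COC1=O | intermediate
21 | (2R,3S)-4-(benzyloxy)-3-(tert-butyldimethylsilyloxy)-2-methylbutan-1-ol | c1ccccc1COC[C@@H](O[Si](C)(C)C(C)(C)C)[C@H](C)CO | intermediate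
22 | (2S,3S)-4-(benzyloxy)-3-(tert-butyldimethylsilyloxy)-2-methylbutanal (C13–C16 aldehyde) | c1ccccc1COC[C@@H](O[Si](C)(C)C(C)(C)C)[C@H](C)C=O | intermediate
23 | pentanedial (glutaraldehyde) | O=CCCCC=O | starting material
24 | (4S,8S)-undeca-1,10-diene-4,8-diol | C=CC[C@@H](O)CCC[C@H](O)CC=C | intermediate
25 | (4S,8S)-4,8-bis[(4-methoxybenzyl)oxy]undeca-1,10-diene | C=CC[C@@H](OCc1ccc(OC)cc1)CCC[C@H](OCc1ccc(OC)cc1)CC=C | intermediate
26 | (4S,8S)-4,8-bis[(4-methoxybenzyl)oxy]undec-10-en-2-one (C3–C12 methyl ketone) | CC(=O)C[C@@H](OCc1ccc(OC)cc1)CCC[C@H](OCc1ccc(OC)cc1)CC=C | intermediate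
27 | C3–C16 aldol adduct: 13-hydroxy-11-ketone, 5,9-bis-PMB, 15-TBS, 16-Bn, terminal vinyl at C3 (C5, C9, C13, C14, C15 as in 46) | c1ccccc1COC[C@@H](O[Si](C)(C)C(C)(C)C)[C@H](C)[C@H](O)CC(=O)C[C@@H](OCc1ccc(OC)cc1)CCC[C@H](OCc1ccc(OC)cc1)CC=C | intermediate
28 | C3–C16 11,13-anti diol, 5,9-bis-PMB, 15-TBS, 16-Bn | c1ccccc1COC[C@@H](O[Si](C)(C)C(C)(C)C)[C@H](C)[C@H](O)C[C@@H](O)C[C@@H](OCc1ccc(OC)cc1)CCC[C@H](OCc1ccc(OC)cc1)CC=C | intermediate
29 | C3–C16 11,13,15-tris-TBS ether, 5,9-bis-PMB, 16-Bn | c1ccccc1COC[C@@H](O[Si](C)(C)C(C)(C)C)[C@H](C)[C@H](O[Si](C)(C)C(C)(C)C)C[C@@H](O[Si](C)(C)C(C)(C)C)C[C@@H](OCc1ccc(OC)cc1)CCC[C@H](OCc1ccc(OC)cc1)CC=C | intermediate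
30 | C3–C16 5,9-diol, 11,13,15-tris-TBS, 16-Bn | c1ccccc1COC[C@@H](O[Si](C)(C)C(C)(C)C)[C@H](C)[C@H](O[Si](C)(C)C(C)(C)C)C[C@@H](O[Si](C)(C)C(C)(C)C)C[C@@H](O)CCC[C@H](O)CC=C | intermediate
31 | C3–C16 5,9,11,13,15-penta-TBS ether, 16-Bn, terminal vinyl at C3 | c1ccccc1COC[C@@H](O[Si](C)(C)C(C)(C)C)[C@H](C)[C@H](O[Si](C)(C)C(C)(C)C)C[C@@H](O[Si](C)(C)C(C)(C)C)C[C@@H](O[Si](C)(C)C(C)(C)C)CCC[C@H](O[Si](C)(C)C(C)(C)C)CC=C | intermediate
32 | vicinal diol from dihydroxylation of 31 (C3 epimers) | c1ccccc1COC[C@@H](O[Si](C)(C)C(C)(C)C)[C@H](C)[C@H](O[Si](C)(C)C(C)(C)C)C[C@@H](O[Si](C)(C)C(C)(C)C)C[C@@H](O[Si](C)(C)C(C)(C)C)CCC[C@H](O[Si](C)(C)C(C)(C)C)CC(O)CO | intermediate (not isolated)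
33 | C3 aldehyde, penta-TBS, 16-Bn | c1ccccc1COC[C@@H](O[Si](C)(C)C(C)(C)C)[C@H](C)[C@H](O[Si](C)(C)C(C)(C)C)C[C@@H](O[Si](C)(C)C(C)(C)C)C[C@@H](O[Si](C)(C)C(C)(C)C)CCC[C@H](O[Si](C)(C)C(C)(C)C)CC=O | intermediate
34 | C1–C16 aldol adduct: C1 imide (Xc), 2-ethyl, 3-hydroxy, penta-TBS, 16-Bn | c1ccccc1COC[C@@H](O[Si](C)(C)C(C)(C)C)[C@H](C)[C@H](O[Si](C)(C)C(C)(C)C)C[C@@H](O[Si](C)(C)C(C)(C)C)C[C@@H](O[Si](C)(C)C(C)(C)C)CCC[C@H](O[Si](C)(C)C(C)(C)C)C[C@@H](O)[C@H](CC)C(=O)N1[C@@H](Cc2ccccc2)COC1=O | intermediate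
35 | C1–C16 hexa-TBS imide, 16-Bn | c1ccccc1COC[C@@H](O[Si](C)(C)C(C)(C)C)[C@H](C)[C@H](O[Si](C)(C)C(C)(C)C)C[C@@H](O[Si](C)(C)C(C)(C)C)C[C@@H](O[Si](C)(C)C(C)(C)C)CCC[C@H](O[Si](C)(C)C(C)(C)C)C[C@@H](O[Si](C)(C)C(C)(C)C)[C@H](CC)C(=O)N1[C@@H](Cc2ccccc2)COC1=O | intermediate
36 | C1–C16 hexa-TBS imide, free C16 hydroxyl | OC[C@@H](O[Si](C)(C)C(C)(C)C)[C@H](C)[C@H](O[Si](C)(C)C(C)(C)C)C[C@@H](O[Si](C)(C)C(C)(C)C)C[C@@H](O[Si](C)(C)C(C)(C)C)CCC[C@H](O[Si](C)(C)C(C)(C)C)C[C@@H](O[Si](C)(C)C(C)(C)C)[C@H](CC)C(=O)N1[C@@H](Cc2ccccc2)COC1=O | intermediate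
37 | C1–C16 hexa-TBS imide, C16 aldehyde | O=C[C@@H](O[Si](C)(C)C(C)(C)C)[C@H](C)[C@H](O[Si](C)(C)C(C)(C)C)C[C@@H](O[Si](C)(C)C(C)(C)C)C[C@@H](O[Si](C)(C)C(C)(C)C)CCC[C@H](O[Si](C)(C)C(C)(C)C)C[C@@H](O[Si](C)(C)C(C)(C)C)[C@H](CC)C(=O)N1[C@@H](Cc2ccccc2)COC1=O | intermediate
38 | C1–C20 (16E,18E)-dienyne imide, hexa-TBS, methyl-capped alkyne | CC#C/C=C/C=C/[C@@H](O[Si](C)(C)C(C)(C)C)[C@H](C)[C@H](O[Si](C)(C)C(C)(C)C)C[C@@H](O[Si](C)(C)C(C)(C)C)C[C@@H](O[Si](C)(C)C(C)(C)C)CCC[C@H](O[Si](C)(C)C(C)(C)C)C[C@@H](O[Si](C)(C)C(C)(C)C)[C@H](CC)C(=O)N1[C@@H](Cc2ccccc2)COC1=O | intermediate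
39 | C1–C20 dienyne peroxy acid, hexa-TBS | CC#C/C=C/C=C/[C@@H](O[Si](C)(C)C(C)(C)C)[C@H](C)[C@H](O[Si](C)(C)C(C)(C)C)C[C@@H](O[Si](C)(C)C(C)(C)C)C[C@@H](O[Si](C)(C)C(C)(C)C)CCC[C@H](O[Si](C)(C)C(C)(C)C)C[C@@H](O[Si](C)(C)C(C)(C)C)[C@H](CC)C(=O)OO | intermediate (not isolated)
40 | C1–C20 dienyne carboxylic acid, hexa-TBS | CC#C/C=C/C=C/[C@@H](O[Si](C)(C)C(C)(C)C)[C@H](C)[C@H](O[Si](C)(C)C(C)(C)C)C[C@@H](O[Si](C)(C)C(C)(C)C)C[C@@H](O[Si](C)(C)C(C)(C)C)CCC[C@H](O[Si](C)(C)C(C)(C)C)C[C@@H](O[Si](C)(C)C(C)(C)C)[C@H](CC)C(=O)O | intermediate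
41 | mixed anhydride of 40 with 2,4,6-trichlorobenzoic acid | CC#C/C=C/C=C/[C@@H](O[Si](C)(C)C(C)(C)C)[C@H](C)[C@H](O[Si](C)(C)C(C)(C)C)C[C@@H](O[Si](C)(C)C(C)(C)C)C[C@@H](O[Si](C)(C)C(C)(C)C)CCC[C@H](O[Si](C)(C)C(C)(C)C)C[C@@H](O[Si](C)(C)C(C)(C)C)[C@H](CC)C(=O)OC(=O)c1c(Cl)cc(Cl)cc1Cl | intermediate (not isolated)
42 | ester-linked bis(dienyne) with six TBS ethers (cyclisation substrate) | CC#C/C=C/C=C/[C@@H](O[Si](C)(C)C(C)(C)C)[C@H](C)[C@H](O[Si](C)(C)C(C)(C)C)C[C@@H](O[Si](C)(C)C(C)(C)C)C[C@@H](O[Si](C)(C)C(C)(C)C)CCC[C@H](O[Si](C)(C)C(C)(C)C)C[C@@H](O[Si](C)(C)C(C)(C)C)[C@H](CC)C(=O)O[C@H](C)[C@H](C)/C=C/C=C/C#CC | intermediate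
43 | macrocyclic 20,21-didehydro (16E,18E,22E,24E)-tetraene-yne with six TBS ethers | CC[C@@H]1C(=O)O[C@H](C)[C@H](C)/C=C/C=C/C#C/C=C/C=C/[C@@H](O[Si](C)(C)C(C)(C)C)[C@H](C)[C@H](O[Si](C)(C)C(C)(C)C)C[C@@H](O[Si](C)(C)C(C)(C)C)C[C@@H](O[Si](C)(C)C(C)(C)C)CCC[C@H](O[Si](C)(C)C(C)(C)C)C[C@H]1O[Si](C)(C)C(C)(C)C | intermediate
44 | macrocyclic 21-triethoxysilyl pentaene, hexa-TBS (C19 and C22 trans; C21 regioisomer drawn) | CC[C@@H]1C(=O)O[C@H](C)[C@H](C)/C=C/C=C/C([Si](OCC)(OCC)OCC)=C/C=C/C=C/[C@@H](O[Si](C)(C)C(C)(C)C)[C@H](C)[C@H](O[Si](C)(C)C(C)(C)C)C[C@@H](O[Si](C)(C)C(C)(C)C)C[C@@H](O[Si](C)(C)C(C)(C)C)CCC[C@H](O[Si](C)(C)C(C)(C)C)C[C@H]1O[Si](C)(C)C(C)(C)C | intermediate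
45 | hexa-TBS ether of the all-E pentaene macrolide | CC[C@@H]1C(=O)O[C@H](C)[C@H](C)/C=C/C=C/C=C/C=C/C=C/[C@@H](O[Si](C)(C)C(C)(C)C)[C@H](C)[C@H](O[Si](C)(C)C(C)(C)C)C[C@@H](O[Si](C)(C)C(C)(C)C)C[C@@H](O[Si](C)(C)C(C)(C)C)CCC[C@H](O[Si](C)(C)C(C)(C)C)C[C@H]1O[Si](C)(C)C(C)(C)C | intermediate
46 | CNP0382847.1 (28-membered pentaene macrolide) | CC[C@@H]1C(=O)O[C@H](C)[C@H](C)/C=C/C=C/C=C/C=C/C=C/[C@@H](O)[C@H](C)[C@H](O)C[C@@H](O)C[C@@H](O)CCC[C@H](O)C[C@H]1O | target

**Step count and risk**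

Total: 35 steps. Longest linear sequence: 21 steps (10 → 19 → 20 → 21 → 22, then 27 → 46; steps 12–15 and 19–35).

The three steps most likely to fail:

1. Step 32 (ring-closing alkyne metathesis). At the dilution needed for a 28-membered ring, cyclisation may be outrun by acyclic oligomerisation and by slow decay of the alkylidyne. The fallback sets out from 17 and 38 and returns at 43. Alcohol 17 is silylated (Et3SiCl, imidazole) to the triethylsilyl ether F1. An excess of F1 and 38 are joined at ordinary concentration by alkyne cross-metathesis (same Mo(≡CC6H4OMe-4)(OSiPh3)3, MS 5 Å) to give the acyclic diene–yne–diene imide F2. LiOH/H2O2 followed by Na2SO3 gives the acid F3. Buffered HF·pyridine at 0 °C removes only the triethylsilyl group to give the seco acid F4. Yamaguchi macrolactonisation (2,4,6-trichlorobenzoyl chloride, Et3N, then slow addition to DMAP in warm toluene) then closes the lactone and gives 43.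

2. Step 33 (trans-hydrosilylation of the tetraene-yne). The flanking dienes may bind the ruthenium centre or be hydrosilylated or isomerised in competition with trans-addition to the triple bond. The fallback sets out from 43 and returns at 45. Cis-semi-reduction with Zn dust activated with Cu(OAc)2 and AgNO3 in MeOH/H2O gives the (20Z)-pentaene F5. Catalytic I2 in CH2Cl2 under diffuse light then equilibrates the Z olefin to the thermodynamically preferred all-E pentaene 45.

3. Step 35 (six-fold desilylation on the pentaene). The hindered C3, C13 and C15 silyl ethers may come off slowly, so that prolonged exposure ionises the C15 pentaenyl carbinol or lets the freed C5 hydroxyl open the lactone. The fallback sets out from 43 and returns at 46. The silyl ethers are removed at the less sensitive enyne stage with HF·pyridine/pyridine to give the hexaol enyne F6. F6 is hydrosilylated ((EtO)3SiH, [Cp*Ru(MeCN)3]PF6, which tolerates free hydroxyls) to the alkenylsilane F7. AgF in THF/MeOH/H2O then gives 46 directly.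

**Further compounds**

F1 | step 32 | triethyl{[(2R,3R,4E,6E)-3-methyldeca-4,6-dien-8-yn-2-yl]oxy}silane | C[C@@H](O[Si](CC)(CC)CC)[C@H](C)/C=C/C=C/C#CC
F2 | step 32 | acyclic C1–C27 diene–yne–diene imide (hexa-TBS, 27-triethylsilyl ether) | C[C@@H](O[Si](CC)(CC)CC)[C@H](C)/C=C/C=C/C#C/C=C/C=C/[C@@H](O[Si](C)(C)C(C)(C)C)[C@H](C)[C@H](O[Si](C)(C)C(C)(C)C)C[C@@H](O[Si](C)(C)C(C)(C)C)C[C@@H](O[Si](C)(C)C(C)(C)C)CCC[C@H](O[Si](C)(C)C(C)(C)C)C[C@@H](O[Si](C)(C)C(C)(C)C)[C@H](CC)C(=O)N1[C@@H](Cc2ccccc2)COC1=O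
F3 | step 32 | acyclic C1–C27 diene–yne–diene acid (hexa-TBS, 27-triethylsilyl ether) | C[C@@H](O[Si](CC)(CC)CC)[C@H](C)/C=C/C=C/C#C/C=C/C=C/[C@@H](O[Si](C)(C)C(C)(C)C)[C@H](C)[C@H](O[Si](C)(C)C(C)(C)C)C[C@@H](O[Si](C)(C)C(C)(C)C)C[C@@H](O[Si](C)(C)C(C)(C)C)CCC[C@H](O[Si](C)(C)C(C)(C)C)C[C@@H](O[Si](C)(C)C(C)(C)C)[C@H](CC)C(=O)O
F4 | step 32 | seco acid (27-hydroxy acid, hexa-TBS) | C[C@@H](O)[C@H](C)/C=C/C=C/C#C/C=C/C=C/[C@@H](O[Si](C)(C)C(C)(C)C)[C@H](C)[C@H](O[Si](C)(C)C(C)(C)C)C[C@@H](O[Si](C)(C)C(C)(C)C)C[C@@H](O[Si](C)(C)C(C)(C)C)CCC[C@H](O[Si](C)(C)C(C)(C)C)C[C@@H](O[Si](C)(C)C(C)(C)C)[C@H](CC)C(=O)O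
F5 | step 33 | (20Z)-pentaene macrolide hexa-TBS ether | CC[C@@H]1C(=O)O[C@H](C)[C@H](C)/C=C/C=C/C=C\C=C\C=C\[C@@H](O[Si](C)(C)C(C)(C)C)[C@H](C)[C@H](O[Si](C)(C)C(C)(C)C)C[C@@H](O[Si](C)(C)C(C)(C)C)C[C@@H](O[Si](C)(C)C(C)(C)C)CCC[C@H](O[Si](C)(C)C(C)(C)C)C[C@H]1O[Si](C)(C)C(C)(C)C
F6 | step 35 | macrocyclic 20,21-didehydro tetraene-yne hexaol | CC[C@@H]1C(=O)O[C@H](C)[C@H](C)/C=C/C=C/C#C/C=C/C=C/[C@@H](O)[C@H](C)[C@H](O)C[C@@H](O)C[C@@H](O)CCC[C@H](O)C[C@H]1O
F7 | step 35 | macrocyclic 21-triethoxysilyl pentaene hexaol | CC[C@@H]1C(=O)O[C@H](C)[C@H](C)/C=C/C=C/C([Si](OCC)(OCC)OCC)=C/C=C/C=C/[C@@H](O)[C@H](C)[C@H](O)C[C@@H](O)C[C@@H](O)CCC[C@H](O)C[C@H]1O
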